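**Retrosynthetic overview**
1. Isolappaol A 23 ⇐ hydrogenolysis of dibenzyl ether 22 ⇐ reduction and lactonisation of 4-oxobutanamide 20 (butyrolactone ring formed last, step 11).
2. Key disconnection: the bond between the two α-carbons of 20. It is made by a sulfonium [3,3] rearrangement between the keteniminium of amide 10 and the (E)-vinyl sulfoxide 16, which acts as a chiral α-formyl cation equivalent; the sulfur stereocentre sets both lactone stereocentres.
3. 10 ⇐ dirhodium-carbenoid C–H insertion of aryl diazoacetate 8 (dihydrofuran ring formed first, step 6) ⇐ iodophenol 3 + benzylic bromide 5 + ethyl diazoacetate 7, all built on dihydroferulic acid pyrrolidide.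
4. 16 ⇐ E-selective reduction of alkynyl sulfoxide 15 ⇐ Andersen sulfinylation of propargylarene 12 (from 5).
5. Ring order: ring A is bought, then the dihydrobenzofuran, then the lactone.

Assumption: enantiopure menthyl p-toluenesulfinate and Rh2(R-PTTL)4 are taken as purchasable; the catalyst enantiomer in step 6 is chosen from recalled precedent for cis-2-aryl-2,3-dihydrobenzofuran-3-carboxylates, and the sulfoxide enantiomer in step 10 by a test reaction.

**Step 1**
Reactants: 1 3-(4-hydroxy-3-methoxyphenyl)propanoic acid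
Product: 2 3-(4-hydroxy-3-methoxyphenyl)-1-(pyrrolidin-1-yl)propan-1-one
Conditions: pyrrolidine, EDC·HCl, HOBt, CH2Cl2, 0 °C → rt
Reagents that add atoms: pyrrolidine C1CCNC1
Why: Carbodiimide amide coupling; the free phenol is tolerated because any aryl ester formed is aminolysed by pyrrolidine, and no stereocentre is involved.

**Step 2**
Reactants: 2 3-(4-hydroxy-3-methoxyphenyl)-1-(pyrrolidin-1-yl)propan-1-one
Product: 3 3-(4-hydroxy-3-iodo-5-methoxyphenyl)-1-(pyrrolidin-1-yl)propan-1-one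
Conditions: I2, NaHCO3, THF/H2O, 0 °C → rt
Reagents that add atoms: iodine [I][I]
Why: Electrophilic aromatic iodination of the phenoxide goes to the only free position ortho to oxygen, since the para position carries the side chain.

**Step 3**
Reactants: 4 [4-(benzyloxy)-3-methoxyphenyl]methanol
Product: 5 1-(benzyloxy)-4-(bromomethyl)-2-methoxybenzene
Conditions: PBr3, Et2O, 0 °C
Reagents that add atoms: phosphorus tribromide BrP(Br)Br
Why: Bromide displaces the activated phosphite ester of an electron-rich benzylic alcohol (alcohol-to-bromide substitution).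

**Step 4**
Reactants: 3 3-(4-hydroxy-3-iodo-5-methoxyphenyl)-1-(pyrrolidin-1-yl)propan-1-one; 5 1-(benzyloxy)-4-(bromomethyl)-2-methoxybenzene
Product: 6 3-(4-{[4-(benzyloxy)-3-methoxyphenyl]methoxy}-3-iodo-5-methoxyphenyl)-1-(pyrrolidin-1-yl)propan-1-one
Conditions: K2CO3, DMF, rt
Reagents that add atoms: none
Why: Williamson ether synthesis; the hindered phenoxide still alkylates cleanly with the reactive benzylic bromide.

**Step 5**
Reactants: 6 3-(4-{[4-(benzyloxy)-3-methoxyphenyl]methoxy}-3-iodo-5-methoxyphenyl)-1-(pyrrolidin-1-yl)propan-1-one; 7 ethyl diazoacetate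
Product: 8 ethyl 2-diazo-2-(2-{[4-(benzyloxy)-3-methoxyphenyl]methoxy}-3-methoxy-5-[3-oxo-3-(pyrrolidin-1-yl)propyl]phenyl)acetate
Conditions: Pd(PPh3)4 (5 mol %), Ag2CO3 (0.5 equiv), Et3N, toluene, rt
Reagents that add atoms: none
Why: Palladium-catalysed cross-coupling of an aryl iodide with the C–H bond of a diazoacetate (oxidative addition, base-assisted palladation of the diazo carbon, reductive elimination) gives the aryldiazoacetate with N2 retained.

**Step 6**
Reactants: 8 ethyl 2-diazo-2-(2-{[4-(benzyloxy)-3-methoxyphenyl]methoxy}-3-methoxy-5-[3-oxo-3-(pyrrolidin-1-yl)propyl]phenyl)acetate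
Product: 10 ethyl (2S,3S)-2-[4-(benzyloxy)-3-methoxyphenyl]-7-methoxy-5-[3-oxo-3-(pyrrolidin-1-yl)propyl]-2,3-dihydro-1-benzofuran-3-carboxylate (trans), via cis ester 9 (not isolated)
Conditions: Rh2(R-PTTL)4 (dirhodium tetrakis[N-phthaloyl-(R)-tert-leucinate], 1 mol %), toluene, −60 °C; then NaOEt, EtOH, 0 °C → rt
Reagents that add atoms: none
Why: Intramolecular dirhodium-carbenoid 1,5-C–H insertion into the electron-rich benzylic ether C–H closes the dihydrofuran ring, the chiral carboxylate ligands selecting one enantiotopic benzylic hydrogen so that C2 forms as S with the ester cis (9); ethoxide enolisation then epimerises only C3 to the thermodynamically preferred trans (2S,3S) ester.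

**Step 7**
Reactants: 5 1-(benzyloxy)-4-(bromomethyl)-2-methoxybenzene; 11 ethynylmagnesium bromide
Product: 12 1-(benzyloxy)-2-methoxy-4-(prop-2-yn-1-yl)benzene
Conditions: CuBr·SMe2 (10 mol %), THF, 0 °C → rt
Reagents that add atoms: none
Why: CuBr-catalysed substitution of a benzylic bromide by an alkynyl Grignard reagent gives the propargylarene.

**Step 8**
Reactants: 12 1-(benzyloxy)-2-methoxy-4-(prop-2-yn-1-yl)benzene; 13 menthyl 4-methylbenzenesulfinate
Product: 15 1-(benzyloxy)-2-methoxy-4-[3-(4-methylbenzenesulfinyl)prop-2-yn-1-yl]benzene, via alkynylmagnesium bromide 14 (not isolated)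
Conditions: EtMgBr, THF, 0 °C; then 13, toluene, −20 °C
Reagents that add atoms: none
Why: Andersen sulfoxide synthesis; the magnesium acetylide displaces menthoxide at sulfur with inversion, so the sulfur stereocentre comes from the sulfinate.

**Step 9**
Reactants: 15 1-(benzyloxy)-2-methoxy-4-[3-(4-methylbenzenesulfinyl)prop-2-yn-1-yl]benzene
Product: 16 1-(benzyloxy)-2-methoxy-4-[(2E)-3-(4-methylbenzenesulfinyl)prop-2-en-1-yl]benzene
Conditions: iBu2AlH, THF, −78 °C
Reagents that add atoms: none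
Why: Conjugate hydroalumination of the alkynyl sulfoxide and protonolysis give the E-vinyl sulfoxide; sulfur is untouched.

**Step 10**
Reactants: 10 ethyl (2S,3S)-2-[4-(benzyloxy)-3-methoxyphenyl]-7-methoxy-5-[3-oxo-3-(pyrrolidin-1-yl)propyl]-2,3-dihydro-1-benzofuran-3-carboxylate; 16 1-(benzyloxy)-2-methoxy-4-[(2E)-3-(4-methylbenzenesulfinyl)prop-2-en-1-yl]benzene
Product: 20 ethyl (2S,3S)-5-{(2R,3R)-3-[4-(benzyloxy)-3-methoxybenzyl]-4-oxo-2-(pyrrolidine-1-carbonyl)butyl}-2-[4-(benzyloxy)-3-methoxyphenyl]-7-methoxy-2,3-dihydro-1-benzofuran-3-carboxylate, via keteniminium triflate 17 (not isolated), via vinyloxysulfonium triflate 18 (not isolated), via thionium triflate 19 (not isolated)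
Conditions: Tf2O (1.05 equiv), 2-fluoropyridine (2.2 equiv), CH2Cl2, −78 → 0 °C; then 16 (1.3 equiv, the enantiomer that delivers 20), −78 °C → rt; then aq. NaHCO3
Reagents that add atoms: water O
Why: Proposed new method: Tf2O and 2-fluoropyridine turn the tertiary amide into keteniminium 17, the sulfinyl oxygen of 16 adds to it, and vinyloxysulfonium 18 undergoes a charge-accelerated [3,3]-sigmatropic sulfonium rearrangement in which the β-carbon of the vinylsulfonium serves as an α-formyl cation (enolonium) equivalent and bonds to the amide α-carbon, so two carbons that are both enolate carbons in normal polarity are joined; a chair transition state with S-tolyl and both benzylic substituents pseudo-equatorial transfers the chosen sulfur configuration to the new centres and the E alkene gives the (2R,3R) pair, after which thionium 19 is hydrolysed to the aldehyde; the closest known reactions are the acid-promoted ynamide/vinyl sulfoxide sulfonium rearrangement to 1,4-dicarbonyls and the Tf2O-mediated α-arylation of amides with aryl sulfoxides.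

**Step 11**
Reactants: 20 ethyl (2S,3S)-5-{(2R,3R)-3-[4-(benzyloxy)-3-methoxybenzyl]-4-oxo-2-(pyrrolidine-1-carbonyl)butyl}-2-[4-(benzyloxy)-3-methoxyphenyl]-7-methoxy-2,3-dihydro-1-benzofuran-3-carboxylate
Product: 22 (3R,4R)-4-[4-(benzyloxy)-3-methoxybenzyl]-3-({(2S,3R)-2-[4-(benzyloxy)-3-methoxyphenyl]-3-(hydroxymethyl)-7-methoxy-2,3-dihydro-1-benzofuran-5-yl}methyl)oxolan-2-one, via diol amide 21 (not isolated)
Conditions: LiBH4, THF/MeOH, 0 °C → rt; then 1 M HCl (aq), THF, 40 °C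
Reagents that add atoms: none
Why: Chemoselective borohydride reduction (aldehyde and ethyl ester reduced, tertiary amide untouched) followed by acid-catalysed lactonisation of the γ-hydroxy amide with loss of pyrrolidine; fast aldehyde reduction freezes the α-stereocentre, and the trans-3,4-disubstituted lactone is also the thermodynamic isomer.

**Step 12**
Reactants: 22 (3R,4R)-4-[4-(benzyloxy)-3-methoxybenzyl]-3-({(2S,3R)-2-[4-(benzyloxy)-3-methoxyphenyl]-3-(hydroxymethyl)-7-methoxy-2,3-dihydro-1-benzofuran-5-yl}methyl)oxolan-2-one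
Product: 23 isolappaol A, (3R,4R)-3-({(2S,3R)-2-(4-hydroxy-3-methoxyphenyl)-3-(hydroxymethyl)-7-methoxy-2,3-dihydro-1-benzofuran-5-yl}methyl)-4-(4-hydroxy-3-methoxybenzyl)oxolan-2-one
Conditions: H2 (1 atm), Pd/C, EtOAc/MeOH, rt
Reagents that add atoms: none
Why: Catalytic hydrogenolysis of the two aryl benzyl ethers, which under neutral conditions at 1 atm cleave much faster than the cyclic benzylic C2–O bond of the dihydrobenzofuran; no stereocentre is touched.

**Compound list**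
1 | 3-(4-hydroxy-3-methoxyphenyl)propanoic acid (dihydroferulic acid) | COc1cc(CCC(=O)O)ccc1O | starting material
2 | 3-(4-hydroxy-3-methoxyphenyl)-1-(pyrrolidin-1-yl)propan-1-one | COc1cc(CCC(=O)N2CCCC2)ccc1O | intermediate
3 | 3-(4-hydroxy-3-iodo-5-methoxyphenyl)-1-(pyrrolidin-1-yl)propan-1-one | COc1cc(CCC(=O)N2CCCC2)cc(I)c1O | intermediate
4 | [4-(benzyloxy)-3-methoxyphenyl]methanol | COc1cc(CO)ccc1OCc1ccccc1 | starting material
5 | 1-(benzyloxy)-4-(bromomethyl)-2-methoxybenzene | COc1cc(CBr)ccc1OCc1ccccc1 | intermediate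
6 | 3-(4-{[4-(benzyloxy)-3-methoxyphenyl]methoxy}-3-iodo-5-methoxyphenyl)-1-(pyrrolidin-1-yl)propan-1-one | COc1cc(CCC(=O)N2CCCC2)cc(I)c1OCc1ccc(OCc2ccccc2)c(OC)c1 | intermediate
7 | ethyl diazoacetate | CCOC(=O)C=[N+]=[N-] | starting material
8 | ethyl 2-diazo-2-(2-{[4-(benzyloxy)-3-methoxyphenyl]methoxy}-3-methoxy-5-[3-oxo-3-(pyrrolidin-1-yl)propyl]phenyl)acetate | CCOC(=O)C(=[N+]=[N-])c1cc(CCC(=O)N2CCCC2)cc(OC)c1OCc1ccc(OCc2ccccc2)c(OC)c1 | intermediate
9 | ethyl (2S,3R)-2-[4-(benzyloxy)-3-methoxyphenyl]-7-methoxy-5-[3-oxo-3-(pyrrolidin-1-yl)propyl]-2,3-dihydro-1-benzofuran-3-carboxylate (cis ester) | O=C(CCc1cc(OC)c2c(c1)[C@@H](C(=O)OCC)[C@@H](c1ccc(OCc3ccccc3)c(OC)c1)O2)N1CCCC1 | intermediate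
10 | ethyl (2S,3S)-2-[4-(benzyloxy)-3-methoxyphenyl]-7-methoxy-5-[3-oxo-3-(pyrrolidin-1-yl)propyl]-2,3-dihydro-1-benzofuran-3-carboxylate (trans ester) | O=C(CCc1cc(OC)c2c(c1)[C@H](C(=O)OCC)[C@@H](c1ccc(OCc3ccccc3)c(OC)c1)O2)N1CCCC1 | intermediate
11 | ethynylmagnesium bromide | C#C[Mg]Br | starting material
12 | 1-(benzyloxy)-2-methoxy-4-(prop-2-yn-1-yl)benzene | C#CCc1ccc(OCc2ccccc2)c(OC)c1 | intermediate
13 | 5-methyl-2-(propan-2-yl)cyclohexyl 4-methylbenzenesulfinate, menthyl p-toluenesulfinate (crystalline diastereomer; hand not drawn here or at sulfur in 15, 16 and 18) | CC1CCC(C(C1)OS(=O)c1ccc(C)cc1)C(C)C | starting material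
14 | {3-[4-(benzyloxy)-3-methoxyphenyl]prop-1-yn-1-yl}magnesium bromide (alkynylmagnesium bromide) | Br[Mg]C#CCc1ccc(OCc2ccccc2)c(OC)c1 | intermediate
15 | 1-(benzyloxy)-2-methoxy-4-[3-(4-methylbenzenesulfinyl)prop-2-yn-1-yl]benzene | Cc1ccc(cc1)S(=O)C#CCc1ccc(OCc2ccccc2)c(OC)c1 | intermediate
16 | 1-(benzyloxy)-2-methoxy-4-[(2E)-3-(4-methylbenzenesulfinyl)prop-2-en-1-yl]benzene | Cc1ccc(cc1)S(=O)/C=C/Cc1ccc(OCc2ccccc2)c(OC)c1 | intermediate
17 | 1-{3-[(2S,3S)-2-[4-(benzyloxy)-3-methoxyphenyl]-3-(ethoxycarbonyl)-7-methoxy-2,3-dihydro-1-benzofuran-5-yl]prop-1-en-1-ylidene}pyrrolidin-1-ium trifluoromethanesulfonate (keteniminium triflate) | C(=C=[N+]1CCCC1)Cc1cc(OC)c2c(c1)[C@H](C(=O)OCC)[C@@H](c1ccc(OCc3ccccc3)c(OC)c1)O2.[O-]S(=O)(=O)C(F)(F)F | intermediate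
18 | {(1E)-3-[4-(benzyloxy)-3-methoxyphenyl]prop-1-en-1-yl}(4-methylphenyl){[(1E)-3-{(2S,3S)-2-[4-(benzyloxy)-3-methoxyphenyl]-3-(ethoxycarbonyl)-7-methoxy-2,3-dihydro-1-benzofuran-5-yl}-1-(pyrrolidin-1-yl)prop-1-en-1-yl]oxy}sulfonium trifluoromethanesulfonate (vinyloxysulfonium triflate) | Cc1ccc(cc1)[S+](O/C(N1CCCC1)=C/Cc1cc(OC)c2c(c1)[C@H](C(=O)OCC)[C@@H](c1ccc(OCc3ccccc3)c(OC)c1)O2)/C=C/Cc1ccc(OCc2ccccc2)c(OC)c1.[O-]S(=O)(=O)C(F)(F)F | intermediate
19 | {(2R,3R)-2-[4-(benzyloxy)-3-methoxybenzyl]-3-({(2S,3S)-2-[4-(benzyloxy)-3-methoxyphenyl]-3-(ethoxycarbonyl)-7-methoxy-2,3-dihydro-1-benzofuran-5-yl}methyl)-4-oxo-4-(pyrrolidin-1-yl)butylidene}(4-methylphenyl)sulfonium trifluoromethanesulfonate (thionium triflate) | Cc1ccc(cc1)[S+]=C[C@H](Cc1ccc(OCc2ccccc2)c(OC)c1)[C@@H](Cc1cc(OC)c2c(c1)[C@H](C(=O)OCC)[C@@H](c1ccc(OCc3ccccc3)c(OC)c1)O2)C(=O)N1CCCC1.[O-]S(=O)(=O)C(F)(F)F | intermediate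
20 | ethyl (2S,3S)-5-{(2R,3R)-3-[4-(benzyloxy)-3-methoxybenzyl]-4-oxo-2-(pyrrolidine-1-carbonyl)butyl}-2-[4-(benzyloxy)-3-methoxyphenyl]-7-methoxy-2,3-dihydro-1-benzofuran-3-carboxylate | O=C[C@H](Cc1ccc(OCc2ccccc2)c(OC)c1)[C@@H](Cc1cc(OC)c2c(c1)[C@H](C(=O)OCC)[C@@H](c1ccc(OCc3ccccc3)c(OC)c1)O2)C(=O)N1CCCC1 | intermediate
21 | (2R,3R)-3-[4-(benzyloxy)-3-methoxybenzyl]-2-({(2S,3R)-2-[4-(benzyloxy)-3-methoxyphenyl]-3-(hydroxymethyl)-7-methoxy-2,3-dihydro-1-benzofuran-5-yl}methyl)-4-hydroxy-1-(pyrrolidin-1-yl)butan-1-one (diol amide) | OC[C@H](Cc1ccc(OCc2ccccc2)c(OC)c1)[C@@H](Cc1cc(OC)c2c(c1)[C@H](CO)[C@@H](c1ccc(OCc3ccccc3)c(OC)c1)O2)C(=O)N1CCCC1 | intermediate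
22 | (3R,4R)-4-[4-(benzyloxy)-3-methoxybenzyl]-3-({(2S,3R)-2-[4-(benzyloxy)-3-methoxyphenyl]-3-(hydroxymethyl)-7-methoxy-2,3-dihydro-1-benzofuran-5-yl}methyl)oxolan-2-one | COc1cc(C[C@H]2COC(=O)[C@@H]2Cc2cc(OC)c3c(c2)[C@H](CO)[C@@H](c2ccc(OCc4ccccc4)c(OC)c2)O3)ccc1OCc1ccccc1 | intermediate
23 | isolappaol A | COc1cc(C[C@H]2COC(=O)[C@@H]2Cc2cc(OC)c3c(c2)[C@H](CO)[C@@H](c2ccc(O)c(OC)c2)O3)ccc1O | target

**Totals**
Total step count: 12. Longest linear sequence: 8 steps (1 → 2 → 3 → 6 → 8 → 10 → 20 → 22 → 23; steps 1, 2, 4, 5, 6, 10, 11, 12).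

**Three steps most likely to fail**

Step 10 (key rearrangement). The risks are Friedel–Crafts capture of keteniminium 17 or thionium 19 by the electron-rich aryl rings, incomplete sulfur-to-carbon chirality transfer, and epimerisation of aldehyde 20 before reduction.

Step 6 (C–H insertion and epimerisation). The risks are eroded enantioselectivity because the amide coordinates the dirhodium catalyst, and ring-opening during the ethoxide epimerisation. The fallback sets out from 8 and comes back at 10; it gives up catalyst control and resolves instead. Insertion with achiral Rh2(esp)2 (CH2Cl2, 0 °C) gives 9 together with its enantiomer ethyl (2R,3S)-2-[4-(benzyloxy)-3-methoxyphenyl]-7-methoxy-5-[3-oxo-3-(pyrrolidin-1-yl)propyl]-2,3-dihydro-1-benzofuran-3-carboxylate F1. NaOEt/EtOH converts the pair into 10 and its enantiomer ethyl (2R,3R)-2-[4-(benzyloxy)-3-methoxyphenyl]-7-methoxy-5-[3-oxo-3-(pyrrolidin-1-yl)propyl]-2,3-dihydro-1-benzofuran-3-carboxylate F2. Preparative chromatography on a chiral stationary phase delivers 10.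

Step 5 (diazoacetate cross-coupling). The risks are slow oxidative addition into the hindered, electron-rich iodide and palladium-induced loss of N2. The fallback sets out from 6 and comes back at 8; it separates C–C bond formation from diazo installation. Negishi coupling of 6 with the Reformatsky reagent BrZnCH2CO2Et (Pd(dba)2, XPhos, THF, 60 °C) gives ethyl 2-(2-{[4-(benzyloxy)-3-methoxyphenyl]methoxy}-3-methoxy-5-[3-oxo-3-(pyrrolidin-1-yl)propyl]phenyl)acetate F3. Regitz diazo transfer (4-acetamidobenzenesulfonyl azide, DBU, MeCN, rt) then gives 8.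

**Further compounds**
F1 | step 6 | ethyl (2R,3S)-2-[4-(benzyloxy)-3-methoxyphenyl]-7-methoxy-5-[3-oxo-3-(pyrrolidin-1-yl)propyl]-2,3-dihydro-1-benzofuran-3-carboxylate | O=C(CCc1cc(OC)c2c(c1)[C@H](C(=O)OCC)[C@H](c1ccc(OCc3ccccc3)c(OC)c1)O2)N1CCCC1
F2 | step 6 | ethyl (2R,3R)-2-[4-(benzyloxy)-3-methoxyphenyl]-7-methoxy-5-[3-oxo-3-(pyrrolidin-1-yl)propyl]-2,3-dihydro-1-benzofuran-3-carboxylate | O=C(CCc1cc(OC)c2c(c1)[C@@H](C(=O)OCC)[C@H](c1ccc(OCc3ccccc3)c(OC)c1)O2)N1CCCC1
F3 | step 5 | ethyl 2-(2-{[4-(benzyloxy)-3-methoxyphenyl]methoxy}-3-methoxy-5-[3-oxo-3-(pyrrolidin-1-yl)propyl]phenyl)acetate | CCOC(=O)Cc1cc(CCC(=O)N2CCCC2)cc(OC)c1OCc1ccc(OCc2ccccc2)c(OC)c1
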